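**Assumption:** the D‑fructose‑derived Shi ketone is taken to give the (R)/(R,R) epoxides drawn (otherwise its enantiomer is used). Ring A carbons are called C‑1 (acetoxy carbon) to C‑6; none of the steps has been run.

## Retrosynthetic overview

1. Target 24 ⇐ Baeyer–Villiger oxidation of methyl ketone 23 (C–O bond made with retention at the quaternary carbon).
2. 23 ⇐ bromonium‑initiated 6‑endo cyclisation of tertiary allylic alcohol 22, terminated by a semipinacol 1,2‑shift of the CH2–hydrindanyl group (ring A formed last).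
3. 22 ⇐ double methyl addition to diketone 21 ⇐ Mukaiyama–Michael union of hydrindenone 11 with the siloxydiene of enone 18.
4. 11 ⇐ aldol condensation (ring D) ⇐ bromocyclohexanone 9 from bromonium/silyl‑enol‑ether cyclisation (ring C) ⇐ Shi epoxide of dienone 4 ⇐ hex‑1‑en‑5‑yne + MVK.
5. 18 ⇐ acetylacetone + formaldehyde + bromochloride 15 ⇐ Shi epoxide of 5‑bromo‑2‑methylpent‑2‑ene. Ring order: C, then D, then A.

## Route

Step 1
Reactants: 1 hex-1-en-5-yne; 2 but-3-en-2-one
Product: 4 (5E)-6-methyldeca-5,9-dien-2-one, via alkenylalane 3 (not isolated)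
Conditions: Me3Al, Cp2ZrCl2 (10 mol %), CH2Cl2, 0 °C to rt; then CuTC (10 mol %), 2, THF, −30 °C; 1 M HCl
Reagents that add atoms: trimethylaluminium, C[Al](C)C
Why: Zr‑catalysed syn‑carboalumination (Negishi) puts Me on the internal alkyne carbon and gives the (E)‑alkenylalane, which adds 1,4 to the enone under Cu catalysis with retention of alkene geometry.

Step 2
Reactants: 4 (5E)-6-methyldeca-5,9-dien-2-one
Product: 5 4-[(2R,3R)-3-(but-3-en-1-yl)-3-methyloxiran-2-yl]butan-2-one
Conditions: Shi ketone (D‑fructose‑derived, 30 mol %), Oxone, K2CO3, Bu4NHSO4, MeCN–DMM–buffer (pH 10.5), 0 °C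
Reagents that add atoms: potassium peroxymonosulfate (Oxone), [K+].[O-]S(=O)(=O)OO
Why: Shi asymmetric epoxidation; the chiral dioxirane attacks the electron‑rich trisubstituted (E)‑alkene (not the vinyl group) through the spiro transition state and sets both epoxide carbons (R,R).

Step 3
Reactants: 5 4-[(2R,3R)-3-(but-3-en-1-yl)-3-methyloxiran-2-yl]butan-2-one
Product: 6 (5S,6R)-5-bromo-6-hydroxy-6-methyldec-9-en-2-one
Conditions: Li2NiBr4, THF, 0 °C to rt
Reagents that add atoms: dilithium tetrabromonickelate, [Li+].[Li+].Br[Ni-2](Br)(Br)Br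
Why: Regioselective SN2 opening of the trisubstituted epoxide by bromide at the less substituted carbon, inverting C‑5 to S and leaving the tertiary alcohol.

Step 4
Reactants: 6 (5S,6R)-5-bromo-6-hydroxy-6-methyldec-9-en-2-one
Product: 7 (5S,6R)-5-bromo-6-chloro-6-methyldec-9-en-2-one
Conditions: HCl (g), CH2Cl2, 0 °C
Reagents that add atoms: hydrogen chloride, Cl
Why: SN1 (Lucas‑type) chlorination with neighbouring‑bromine participation; the bromonium ion is opened by chloride at the tertiary carbon, so C‑6 is retained by double inversion and C‑5 is untouched.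

Step 5
Reactants: 7 (5S,6R)-5-bromo-6-chloro-6-methyldec-9-en-2-one
Product: 8 trimethyl{[(5S,6R)-5-bromo-6-chloro-6-methyldeca-1,9-dien-2-yl]oxy}silane
Conditions: LDA, THF, −78 °C; TMSCl
Reagents that add atoms: chlorotrimethylsilane, C[Si](C)(C)Cl
Why: Kinetic deprotonation of the methyl ketone on the CH3 side and O‑silylation give the terminal silyl enol ether.

Step 6
Reactants: 8 trimethyl{[(5S,6R)-5-bromo-6-chloro-6-methyldeca-1,9-dien-2-yl]oxy}silane
Product: 9 (3S,4S)-4-bromo-3-(but-3-en-1-yl)-3-methylcyclohexan-1-one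
Conditions: TiCl4, CH2Cl2, −78 to −40 °C; aq. NaHCO3
Reagents that add atoms: none
Why: Lewis‑acid ionisation of the tertiary chloride with anchimeric Br gives a configurationally defined bromonium ion that the silyl enol ether opens 6‑endo at the tertiary carbon through a chair (Reetz‑type tert‑alkylation, bromonium cation–olefin cyclisation), anti to Br, which sets C‑3 (S) next to C‑4 (S) with Br equatorial and cis to the methyl.

Step 7
Reactants: 9 (3S,4S)-4-bromo-3-(but-3-en-1-yl)-3-methylcyclohexan-1-one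
Product: 11 (7S,7aS)-7-bromo-7a-methyl-1,2,5,6,7,7a-hexahydro-4H-inden-4-one, via keto-aldehyde 10 (not isolated)
Conditions: O3, CH2Cl2–MeOH, −78 °C; Me2S; then p‑TsOH (cat.), benzene, 80 °C
Reagents that add atoms: ozone, [O-][O+]=O
Why: Ozonolysis of the vinyl group to the aldehyde, then acid‑catalysed intramolecular aldol condensation of C‑2 onto it (only this mode gives a five‑membered ring, and dehydration to the conjugated enone drives it).

Step 8
Reactants: 12 5-bromo-2-methylpent-2-ene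
Product: 13 (2R)-2-(2-bromoethyl)-3,3-dimethyloxirane
Conditions: Shi ketone (D‑fructose‑derived, 30 mol %), Oxone, K2CO3, Bu4NHSO4, MeCN–DMM–buffer, 0 °C
Reagents that add atoms: potassium peroxymonosulfate (Oxone), [K+].[O-]S(=O)(=O)OO
Why: Shi asymmetric epoxidation of the trisubstituted alkene sets the (R) epoxide carbon that becomes ring‑A C‑4.

Step 9
Reactants: 13 (2R)-2-(2-bromoethyl)-3,3-dimethyloxirane
Product: 14 (3S)-3,5-dibromo-2-methylpentan-2-ol
Conditions: Li2NiBr4, THF, 0 °C to rt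
Reagents that add atoms: dilithium tetrabromonickelate, [Li+].[Li+].Br[Ni-2](Br)(Br)Br
Why: SN2 epoxide opening by bromide at the secondary carbon with inversion gives the (S) C–Br centre.

Step 10
Reactants: 14 (3S)-3,5-dibromo-2-methylpentan-2-ol
Product: 15 (3S)-1,3-dibromo-4-chloro-4-methylpentane
Conditions: HCl (g), CH2Cl2, 0 °C
Reagents that add atoms: hydrogen chloride, Cl
Why: SN1 chlorination of the tertiary alcohol through the bromonium ion (opened at the non‑stereogenic CMe2 carbon) leaves the C–Br centre unchanged.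

Step 11
Reactants: 15 (3S)-1,3-dibromo-4-chloro-4-methylpentane; 16 pentane-2,4-dione
Product: 17 3-[(3S)-3-bromo-4-chloro-4-methylpentyl]pentane-2,4-dione
Conditions: K2CO3, acetone, 56 °C
Reagents that add atoms: none
Why: SN2 C‑alkylation of the acetylacetone enolate by the primary bromide; the hindered secondary bromide and the tertiary chloride do not react.

Step 12
Reactants: 17 3-[(3S)-3-bromo-4-chloro-4-methylpentyl]pentane-2,4-dione
Product: 18 (6S)-6-bromo-7-chloro-7-methyl-3-methylideneoctan-2-one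
Conditions: 37 % aq. HCHO, K2CO3, THF, rt
Reagents that add atoms: formaldehyde, C=O
Why: Deacetylative α‑methylenation: aldol addition to formaldehyde, acetyl transfer to the new alkoxide (retro‑Claisen) and E1cB loss of acetate give the α‑methylene ketone.

Step 13
Reactants: 18 (6S)-6-bromo-7-chloro-7-methyl-3-methylideneoctan-2-one; 11 (7S,7aS)-7-bromo-7a-methyl-1,2,5,6,7,7a-hexahydro-4H-inden-4-one
Product: 21 (3S,3aS,7S,7aS)-7-bromo-3-[(6S)-6-bromo-7-chloro-7-methyl-3-methylidene-2-oxooctyl]-7a-methyloctahydro-4H-inden-4-one, via siloxydiene 19 (not isolated), via silyl enol ether adduct 20 (not isolated)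
Conditions: Et3N (1.2 equiv), TMSOTf (1.5 equiv), CH2Cl2, 0 °C; then 11, −78 °C; 1 M HCl, THF
Reagents that add atoms: none
Why: Mukaiyama–Michael addition of the in situ 2‑siloxydiene to the enone, with attack on the ring‑D β‑carbon anti to the angular methyl (sets C‑3 S); protonation of the silyl enol ether (equilibrated if needed) gives the trans ring fusion (C‑3a S), favoured because the C‑3 chain and C‑4 are then trans on the cyclopentane.

Step 14
Reactants: 21 (3S,3aS,7S,7aS)-7-bromo-3-[(6S)-6-bromo-7-chloro-7-methyl-3-methylidene-2-oxooctyl]-7a-methyloctahydro-4H-inden-4-one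
Product: 22 (3S,3aS,4R,7S,7aS)-7-bromo-3-[(6S)-6-bromo-7-chloro-2-hydroxy-2,7-dimethyl-3-methylideneoctyl]-4,7a-dimethyloctahydro-1H-inden-4-ol (both epimers at the side-chain carbinol)
Conditions: MeLi, CeCl3 (excess), THF, −78 °C
Reagents that add atoms: methyllithium, [Li]C
Why: Non‑basic organocerium 1,2‑addition to both ketones; at C‑4 methyl enters equatorially because the axial face is blocked by the syn‑axial angular methyl, giving the axial alcohol (4R), while the side‑chain carbinol epimers converge in step 15.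

Step 15
Reactants: 22 (3S,3aS,4R,7S,7aS)-7-bromo-3-[(6S)-6-bromo-7-chloro-2-hydroxy-2,7-dimethyl-3-methylideneoctyl]-4,7a-dimethyloctahydro-1H-inden-4-ol
Product: 23 1-[(1S,4S)-4-bromo-1-{[(1S,3aS,4S,7R,7aS)-4-bromo-7-hydroxy-3a,7-dimethyloctahydro-1H-inden-1-yl]methyl}-3,3-dimethylcyclohexyl]ethan-1-one
Conditions: (CF3)2CHOH, NaHCO3, 0 °C to rt
Reagents that add atoms: none
Why: Proposed new method: solvolysis of the β‑bromo tertiary chloride gives, with anchimeric Br, a single bromonium ion that the 1,1‑disubstituted alkene opens 6‑endo at CMe2 through a chair with Br equatorial, and as the C‑1 cation develops the antiperiplanar CH2–hydrindanyl group shifts from the carbinol carbon to C‑1 (semipinacol 1,2‑shift), so it ends equatorial and trans to Br while the new acetyl is axial and cis to Br (C‑1 S from C‑4 S); the closest known reactions are the enantiospecific solvolytic bromonium polyene cyclisation of vicinal bromochlorides and the Prins–pinacol cyclisation, and their combination is untested.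

Step 16
Reactants: 23 1-[(1S,4S)-4-bromo-1-{[(1S,3aS,4S,7R,7aS)-4-bromo-7-hydroxy-3a,7-dimethyloctahydro-1H-inden-1-yl]methyl}-3,3-dimethylcyclohexyl]ethan-1-one
Product: 24 (1S,4S)-4-bromo-1-{[(1S,3aS,4S,7R,7aS)-4-bromo-7-hydroxy-3a,7-dimethyloctahydro-1H-inden-1-yl]methyl}-3,3-dimethylcyclohexyl acetate
Conditions: m‑CPBA, NaHCO3, CH2Cl2, rt
Reagents that add atoms: 3-chloroperbenzoic acid, OOC(=O)c1cccc(Cl)c1
Why: Baeyer–Villiger oxidation; the tertiary alkyl group migrates in preference to methyl with retention, so the axial acetyl becomes the axial acetate and the free tertiary alcohol is never acylated.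

## Compound list

1 | hex-1-en-5-yne | C#CCCC=C | starting material
2 | but-3-en-2-one | CC(=O)C=C | starting material
3 | dimethyl[(1E)-2-methylhexa-1,5-dien-1-yl]alumane | C[Al](C)/C=C(\C)CCC=C | intermediate
4 | (5E)-6-methyldeca-5,9-dien-2-one | CC(=O)CC/C=C(\C)CCC=C | intermediate
5 | 4-[(2R,3R)-3-(but-3-en-1-yl)-3-methyloxiran-2-yl]butan-2-one | CC(=O)CC[C@H]1O[C@]1(C)CCC=C | intermediate
6 | (5S,6R)-5-bromo-6-hydroxy-6-methyldec-9-en-2-one | CC(=O)CC[C@H](Br)[C@](C)(O)CCC=C | intermediate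
7 | (5S,6R)-5-bromo-6-chloro-6-methyldec-9-en-2-one | CC(=O)CC[C@H](Br)[C@](C)(Cl)CCC=C | intermediate
8 | trimethyl{[(5S,6R)-5-bromo-6-chloro-6-methyldeca-1,9-dien-2-yl]oxy}silane | C=C(O[Si](C)(C)C)CC[C@H](Br)[C@](C)(Cl)CCC=C | intermediate
9 | (3S,4S)-4-bromo-3-(but-3-en-1-yl)-3-methylcyclohexan-1-one | O=C1C[C@](C)(CCC=C)[C@@H](Br)CC1 | intermediate
10 | 3-[(1S,2S)-2-bromo-1-methyl-5-oxocyclohexyl]propanal | O=C1C[C@](C)(CCC=O)[C@@H](Br)CC1 | intermediate
11 | (7S,7aS)-7-bromo-7a-methyl-1,2,5,6,7,7a-hexahydro-4H-inden-4-one | O=C1CC[C@H](Br)[C@@]2(C)CCC=C12 | intermediate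
12 | 5-bromo-2-methylpent-2-ene | CC(C)=CCCBr | starting material
13 | (2R)-2-(2-bromoethyl)-3,3-dimethyloxirane | BrCC[C@H]1OC1(C)C | intermediate
14 | (3S)-3,5-dibromo-2-methylpentan-2-ol | BrCC[C@H](Br)C(C)(C)O | intermediate
15 | (3S)-1,3-dibromo-4-chloro-4-methylpentane | BrCC[C@H](Br)C(C)(C)Cl | intermediate
16 | pentane-2,4-dione | CC(=O)CC(C)=O | starting material
17 | 3-[(3S)-3-bromo-4-chloro-4-methylpentyl]pentane-2,4-dione | CC(=O)C(CC[C@H](Br)C(C)(C)Cl)C(C)=O | intermediate
18 | (6S)-6-bromo-7-chloro-7-methyl-3-methylideneoctan-2-one | CC(=O)C(=C)CC[C@H](Br)C(C)(C)Cl | intermediate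
19 | {[(6S)-6-bromo-7-chloro-7-methyl-3-methylideneoct-1-en-2-yl]oxy}trimethylsilane | C=C(O[Si](C)(C)C)C(=C)CC[C@H](Br)C(C)(C)Cl | intermediate
20 | (3S,7S,7aS)-7-bromo-3-[(6S)-6-bromo-7-chloro-7-methyl-3-methylidene-2-oxooctyl]-7a-methyl-4-[(trimethylsilyl)oxy]-2,3,5,6,7,7a-hexahydro-1H-indene | C=C(CC[C@H](Br)C(C)(C)Cl)C(=O)C[C@@H]1CC[C@]2(C)[C@@H](Br)CCC(O[Si](C)(C)C)=C12 | intermediate
21 | (3S,3aS,7S,7aS)-7-bromo-3-[(6S)-6-bromo-7-chloro-7-methyl-3-methylidene-2-oxooctyl]-7a-methyloctahydro-4H-inden-4-one | C=C(CC[C@H](Br)C(C)(C)Cl)C(=O)C[C@@H]1CC[C@]2(C)[C@@H](Br)CCC(=O)[C@@H]12 | intermediate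
22 | (3S,3aS,4R,7S,7aS)-7-bromo-3-[(6S)-6-bromo-7-chloro-2-hydroxy-2,7-dimethyl-3-methylideneoctyl]-4,7a-dimethyloctahydro-1H-inden-4-ol | C=C(CC[C@H](Br)C(C)(C)Cl)C(C)(O)C[C@@H]1CC[C@]2(C)[C@@H](Br)CC[C@@](C)(O)[C@@H]12 | intermediate
23 | 1-[(1S,4S)-4-bromo-1-{[(1S,3aS,4S,7R,7aS)-4-bromo-7-hydroxy-3a,7-dimethyloctahydro-1H-inden-1-yl]methyl}-3,3-dimethylcyclohexyl]ethan-1-one | CC(=O)[C@]1(C[C@@H]2CC[C@]3(C)[C@@H](Br)CC[C@@](C)(O)[C@@H]23)CC[C@H](Br)C(C)(C)C1 | intermediate
24 | (1S,4S)-4-bromo-1-{[(1S,3aS,4S,7R,7aS)-4-bromo-7-hydroxy-3a,7-dimethyloctahydro-1H-inden-1-yl]methyl}-3,3-dimethylcyclohexyl acetate | CC(=O)O[C@]1(C[C@@H]2CC[C@]3(C)[C@@H](Br)CC[C@@](C)(O)[C@@H]23)CC[C@H](Br)C(C)(C)C1 | target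

## Step count and risks

Total steps: 16. Longest linear sequence: 11 (steps 1–7, then 13–16); steps 8–12 form the convergent branch.

**Step 15 (proposed new cascade).** It could fail through methyl rather than CH2R migration, epoxide formation or elimination at the C‑1 cation, or a stepwise shift that erodes the C‑1/C‑4 relationship. The fallback uses known chemistry, sets out from 2 and 11 and returns at 24, but gives up stereocontrol at C‑1. Cu‑catalysed 1,4‑addition of 2‑methylprop‑1‑enylmagnesium bromide to 2 gives 6-methylhept-5-en-2-one F1. Shi epoxidation gives 4-[(2R)-3,3-dimethyloxiran-2-yl]butan-2-one F2. Li2NiBr4 gives (5S)-5-bromo-6-hydroxy-6-methylheptan-2-one F3 and HCl gives (5S)-5-bromo-6-chloro-6-methylheptan-2-one F4. Its kinetic silyl enol ether {[(5S)-5-bromo-6-chloro-6-methylhept-1-en-2-yl]oxy}trimethylsilane F5 is added to 11 (Mukaiyama–Michael, TMSOTf cat.) to give (3S,3aS,7S,7aS)-7-bromo-3-[(5S)-5-bromo-6-chloro-6-methyl-2-oxoheptyl]-7a-methyloctahydro-4H-inden-4-one F6. Wittig methylenation of the unhindered side‑chain ketone gives (3S,3aS,7S,7aS)-7-bromo-3-[(5S)-5-bromo-6-chloro-6-methyl-2-methylideneheptyl]-7a-methyloctahydro-4H-inden-4-one F7. MeLi/CeCl3 then gives (3S,3aS,4R,7S,7aS)-7-bromo-3-[(5S)-5-bromo-6-chloro-6-methyl-2-methylideneheptyl]-4,7a-dimethyloctahydro-1H-inden-4-ol F8. Solvolysis of F8 in HFIP–AcOH/NaOAc (bromonium cyclisation, acetate capture of the tertiary cation) gives 24 mixed with its C‑1 epimer, which must be separated.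

**Step 13 (Mukaiyama–Michael union).** The vinyl ketone product can undergo a second Michael addition (annulation), the Lewis acid may ionise the tertiary chloride, and the facial selectivity at C‑3 and the ring‑fusion protonation are predicted, not proven. The fallback sets out from 17 and 11 and returns at 21. 17 is converted (TMSOTf, Et3N) into its bis‑silyl dienol ether {[3-[(3S)-3-bromo-4-chloro-4-methylpentyl]penta-1,3-diene-2,4-diyl]bis(oxy)}bis(trimethylsilane) F9. F9 adds to 11 through its terminal carbon (vinylogous Mukaiyama–Michael) to give 3-[(3S)-3-bromo-4-chloro-4-methylpentyl]-1-[(3S,3aS,7S,7aS)-7-bromo-7a-methyl-4-oxooctahydro-1H-inden-3-yl]pentane-2,4-dione F10, which has no enone to cyclise onto. Deacetylative methylenation (aq. HCHO, K2CO3), with loss of the less hindered acetyl, then gives 21.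

**Step 4 (tertiary chloride from the δ‑keto bromohydrin).** Hemiketal formation, ketone‑oxygen capture of the bromonium ion, elimination or chloride attack at the secondary carbon could lower yield or enantiopurity. The fallback sets out from 1 and returns at 7, installing Br and Cl before the ketone exists. Carboalumination of 1 and trapping of the alanate with paraformaldehyde gives (2E)-3-methylhepta-2,6-dien-1-ol F11. Catalytic enantioselective bromochlorination of this allylic alcohol (NBS, ClTi(OiPr)3, chiral Schiff‑base ligand) gives (2S,3R)-2-bromo-3-chloro-3-methylhept-6-en-1-ol F12. Triflation gives (2S,3R)-2-bromo-3-chloro-3-methylhept-6-en-1-yl trifluoromethanesulfonate F13, and displacement with the lithium enolate of acetone gives 7.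

Further compounds
F1 | step 15 | 6-methylhept-5-en-2-one | CC(=O)CCC=C(C)C
F2 | step 15 | 4-[(2R)-3,3-dimethyloxiran-2-yl]butan-2-one | CC(=O)CC[C@H]1OC1(C)C
F3 | step 15 | (5S)-5-bromo-6-hydroxy-6-methylheptan-2-one | CC(=O)CC[C@H](Br)C(C)(C)O
F4 | step 15 | (5S)-5-bromo-6-chloro-6-methylheptan-2-one | CC(=O)CC[C@H](Br)C(C)(C)Cl
F5 | step 15 | {[(5S)-5-bromo-6-chloro-6-methylhept-1-en-2-yl]oxy}trimethylsilane | C=C(O[Si](C)(C)C)CC[C@H](Br)C(C)(C)Cl
F6 | step 15 | (3S,3aS,7S,7aS)-7-bromo-3-[(5S)-5-bromo-6-chloro-6-methyl-2-oxoheptyl]-7a-methyloctahydro-4H-inden-4-one | O=C(CC[C@H](Br)C(C)(C)Cl)C[C@@H]1CC[C@]2(C)[C@@H](Br)CCC(=O)[C@@H]12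
F7 | step 15 | (3S,3aS,7S,7aS)-7-bromo-3-[(5S)-5-bromo-6-chloro-6-methyl-2-methylideneheptyl]-7a-methyloctahydro-4H-inden-4-one | C=C(CC[C@H](Br)C(C)(C)Cl)C[C@@H]1CC[C@]2(C)[C@@H](Br)CCC(=O)[C@@H]12
F8 | step 15 | (3S,3aS,4R,7S,7aS)-7-bromo-3-[(5S)-5-bromo-6-chloro-6-methyl-2-methylideneheptyl]-4,7a-dimethyloctahydro-1H-inden-4-ol | C=C(CC[C@H](Br)C(C)(C)Cl)C[C@@H]1CC[C@]2(C)[C@@H](Br)CC[C@@](C)(O)[C@@H]12
F9 | step 13 | {[3-[(3S)-3-bromo-4-chloro-4-methylpentyl]penta-1,3-diene-2,4-diyl]bis(oxy)}bis(trimethylsilane) | C=C(O[Si](C)(C)C)C(CC[C@H](Br)C(C)(C)Cl)=C(C)O[Si](C)(C)C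
F10 | step 13 | 3-[(3S)-3-bromo-4-chloro-4-methylpentyl]-1-[(3S,3aS,7S,7aS)-7-bromo-7a-methyl-4-oxooctahydro-1H-inden-3-yl]pentane-2,4-dione | CC(=O)C(CC[C@H](Br)C(C)(C)Cl)C(=O)C[C@@H]1CC[C@]2(C)[C@@H](Br)CCC(=O)[C@@H]12
F11 | step 4 | (2E)-3-methylhepta-2,6-dien-1-ol | OC/C=C(\C)CCC=C
F12 | step 4 | (2S,3R)-2-bromo-3-chloro-3-methylhept-6-en-1-ol | OC[C@H](Br)[C@](C)(Cl)CCC=C
F13 | step 4 | (2S,3R)-2-bromo-3-chloro-3-methylhept-6-en-1-yl trifluoromethanesulfonate | O=S(=O)(OC[C@H](Br)[C@](C)(Cl)CCC=C)C(F)(F)F
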